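**Analysis of the target**

The target is a flavanone: benzene ring A is fused to a dihydropyranone ring C (O1, C2, C3, C4, C4a, C8a), and ring C carries a second benzene ring B at C2. Ring A has a free hydroxyl at C7 flanked by 3-methylbut-2-enyl (prenyl) groups at C6 and C8, with C5 unsubstituted. Ring B has a 4'-hydroxyl with one ortho prenyl group at C3'. The only stereocentre is C2, with S configuration (checked against the SMILES: O1 > C1' > C3 > H). It is benzylic, bound to O1 and β to the C4 ketone, so no neighbouring centre can relay its configuration, and it is lost whenever ring C opens, either by retro-oxa-Michael reaction under base or by ionisation of O1–C2 under strong acid. The three prenyl groups are the second liability: each lies ortho to a phenol and closes to a 2,2-dimethylchroman under acid, they react with electrophilic oxidants, and they rule out hydrogenolysis and benzylic C–H oxidation. The difficulty is therefore concentrated in one point: C2 must be made enantioselectively on a molecule that tolerates neither strong acid nor base. The strategy rests on the observation that O1–C8a=C4a–C4 is the oxa-diene of an ortho-quinone methide obtainable from a ring A salicylaldehyde, and that C2–C3 with ring B attached is a para-oxygenated styrene. If C4 is carried as a methyl ether, joining the two builds ring C, two skeletal bonds and the stereocentre at once, and the ketone follows without oxidising any C–H bond.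

**Retrosynthetic reasoning**

- **17 ⇒ 16.** The two phenolic O–H bonds are traced back to silyl ethers. Free phenols ortho to prenyl groups would not survive the acid of the ring-forming step, and aryl silyl ethers can be removed at the end by buffered fluoride, which is neither acidic enough to cyclise a prenyl group nor basic enough to open ring C.

- **16 ⇒ 15 ⇒ 14.** The C4 carbonyl is taken back to the secondary alcohol 15 and then to the methyl ether 14. This is a change of functional group only: the C4–O bond is already present, and the ether oxygen is exchanged by solvolysis through a benzylic cation stabilised by O1 and O7. The forward steps must do this under acid mild enough to leave O1–C2 intact, and then oxidise a benzylic alcohol in the presence of three alkenes. The configuration at C4 is irrelevant because it ends as a carbonyl.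

- **14 ⇒ 7 + 11 (through 12 and 13).** C3–C4 and O1–C2 are cut together. No other disconnection removes ring C, two skeletal bonds and the stereocentre in one step while leaving two fully substituted arenes as fragments. Forward, aldehyde 7 is converted by an orthoester into acetal 12, which ionises to the quinone methide 13, and styrene 11 adds across it. The reaction must discriminate the two faces of a planar intermediate with a chiral counteranion, place the aryl group at C2, and select the styrene over three prenyl alkenes.

- **7 ⇒ 6 ⇒ 5 ⇒ 3 + 4 ⇒ 2 ⇒ 1.** The silyl ether of 7 is removed first (6). Silylation should be selective because the C2 hydroxyl is tied up in a hydrogen bond to the formyl group. The two aryl–prenyl bonds are then cut back to aryl bromides (3) and stannane 4. Direct prenylation of a resorcinol gives O/C and positional mixtures, whereas bromination of 1 places halogen exactly on the two doubly activated positions. The phenols are masked as acetates (3, 5) during the coupling because acidic phenols would protonate an allylic stannane, and acetates come off under conditions harmless to prenyl groups.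

- **11 ⇒ 10 ⇒ 9 + 4 ⇒ 8.** The vinyl group is taken back to the aldehyde of 10 (one-carbon olefination). The prenyl group is cut to the bromide of 9 and stannane 4, and the silyl ether to the phenol of 8. The silyl group is installed first so that the coupling sees no acidic OH, and so that the same protecting group serves through the cycloaddition, where a para silyloxy group keeps the styrene nucleophilic.

**Alternatives that were turned down**

**Alternative 1:** Ring A is dismantled instead of ring C. The bonds C7–C8, C4a–C8a and C6–C7 are cut, leading to the unsaturated diazoketone A2, (E)-1-diazo-7-methylocta-3,6-dien-2-one, and the siloxyalkyne A3, triisopropyl[(5-methylhex-4-en-1-ynyl)oxy]silane.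
- Forward key step: irradiation of A2 causes a Wolff rearrangement to a vinylketene, which adds to A3 in a [2+2] sense. The vinylcyclobutenone opens (4π) to a dienylketene, which closes (6π) and tautomerises to phenol A1, 2,6-bis(3-methylbut-2-enyl)-3-(triisopropylsilyloxy)phenol.
- For it: both prenyl groups and both oxygens of ring A are placed without any regiochemical question, the oxygens emerge differentiated, and no tin or palladium is needed. On these points it is stronger than the chosen route, which needs protection, cross-coupling, deprotection and a site-selective silylation.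
- Against it: the cascade builds a benzene ring that is commercially available in resorcinol form. A1 still lacks the C4 carbon at C4a, and ring C and C2 are not addressed, so an asymmetric ring closure would still have to follow. The ketenes are generated next to two trisubstituted alkenes that can compete with the alkyne, and A2 and A3 each need several steps.
- Comparison: the chosen strategy spends its one demanding step on ring C and the stereocentre, and reaches ring A by five routine steps.

**Alternative 2:** Ring A is cut at C8–C8a and C4a–C5. This gives the enantioenriched dihydropyranone A5, (2S)-2-[4-(tert-butyldimethylsilyloxy)-3-(3-methylbut-2-enyl)phenyl]-5-iodo-2,3-dihydro-4H-pyran-4-one, which already contains ring C and C2, and the diene A6, trimethyl{[1-methoxy-7-methyl-2-(3-methylbut-2-enyl)octa-1,3,6-trien-3-yl]oxy}silane.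
- Forward key step: A6 adds across the C5=C6 bond of A5 with its nucleophilic terminus at the oxygen-bearing carbon. Loss of the alkoxy group and of the halide by two eliminations aromatises the adduct to A4, the 4'-O-silyl ether of the target.
- For it: C2 would come from a well-established catalytic asymmetric hetero-Diels–Alder reaction of aldehyde 10 with a siloxydiene. This is more secure than the chosen key step, and A4 is one desilylation from the target.
- Against it: the dienophile is the alkene of a vinylogous ester, electronically poor as an acceptor and hindered by iodine. A6 is substituted on all four diene carbons, with a prenyl group on the reacting terminus, so its geometry and s-cis conformation are problematic and its skipped alkenes can isomerise. The heat or Lewis acid needed would endanger C2 of A5 through opening of the β-aryloxy ketone.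
- Comparison: this alternative is stronger on the reliability of asymmetric induction. The chosen strategy offers aromatic fragments whose substitution is fixed by classical arene chemistry, a shorter sequence, and a key step that is tested early on simple material.

**Alternative 3:** Ring C is cut at the aryl ether bond O1–C8a. The precursor is the bromo alcohol A8, (1S)-3-[2-bromo-4-(methoxymethoxy)-3,5-bis(3-methylbut-2-enyl)phenyl]-3-(tert-butyldimethylsilyloxy)-1-[4-(methoxymethoxy)-3-(3-methylbut-2-enyl)phenyl]propan-1-ol.
- Forward key step: a palladium catalyst with a bulky binaphthyl dialkylphosphine and a carbonate base joins the C2 hydroxyl to the C8a bromide, giving the protected flavan A7.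
- For it: intramolecular palladium-catalysed C–O coupling of secondary alcohols to chromans is a known reaction type. The carbinol C–O bond is untouched, so the configuration is retained, and the stereocentre could come from a dependable asymmetric ketone reduction. In predictability of the stereochemical outcome it is stronger than the chosen key step.
- Against it: the bromide sits between the C8 prenyl group and the C4a side chain on an electron-rich ring. The palladium alkoxide of a secondary benzylic alcohol readily undergoes β-hydride elimination, giving ketone and debrominated arene, and the resulting palladium hydride can move the prenyl double bonds into conjugation. The methoxymethyl ethers must finally be removed by acid from phenols flanked by prenyl groups. A8 itself needs a long linear sequence to a hexasubstituted ring A.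
- Comparison: the chosen strategy is convergent and shorter and ends with a buffered fluoride step instead of an acid deprotection.

Key step: step 9

Assumption: the sense of induction of the confined acid in step 9 cannot be predicted with certainty, so the catalyst enantiomer that delivers the (2S) adduct is taken to be the one used; both enantiomers are equally accessible from (R)- or (S)-BINOL.

**Route**

Step 1
Reactants: 1 2,4-dihydroxybenzaldehyde
Product: 2 3,5-dibromo-2,4-dihydroxybenzaldehyde
Conditions: Br2 (2.1 equiv), AcOH, rt
Reagents that add atoms: bromine, BrBr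
Why: Electrophilic aromatic bromination; C3 and C5 are each ortho or para to both hydroxyl groups, whereas C6 is meta to both and ortho to the formyl group, so two equivalents of bromine should stop at the 3,5-dibromide.

Step 2
Reactants: 2 3,5-dibromo-2,4-dihydroxybenzaldehyde
Product: 3 2,4-diacetoxy-3,5-dibromobenzaldehyde
Conditions: Ac2O (3 equiv), pyridine, DMAP (5 mol%), CH2Cl2, 0 °C to rt
Reagents that add atoms: acetic anhydride, CC(=O)OC(C)=O
Why: DMAP-catalysed O-acylation of both phenols; the acetates remove the acidic OH groups that would protonate the allylic stannane in step 3 and can later be cleaved without touching prenyl groups.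

Step 3
Reactants: 3 2,4-diacetoxy-3,5-dibromobenzaldehyde; 4 tributyl(3-methylbut-2-enyl)stannane
Product: 5 2,4-diacetoxy-3,5-bis(3-methylbut-2-enyl)benzaldehyde
Conditions: 4 (2.5 equiv), Pd(PPh3)4 (10 mol%), toluene, 105 °C
Reagents that add atoms: tributyl(3-methylbut-2-enyl)stannane (compound 4), CC(C)=CC[Sn](CCCC)(CCCC)CCCC
Why: Twofold Stille coupling under neutral conditions, which tolerate the aldehyde and the aryl acetates; reductive elimination from the aryl(allyl)palladium intermediate should occur at the unsubstituted allyl terminus and give the linear prenyl group at both positions.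

Step 4
Reactants: 5 2,4-diacetoxy-3,5-bis(3-methylbut-2-enyl)benzaldehyde
Product: 6 2,4-dihydroxy-3,5-bis(3-methylbut-2-enyl)benzaldehyde
Conditions: K2CO3 (0.3 equiv), MeOH, 0 °C to rt; aq. NH4Cl
Reagents that add atoms: none
Why: Base-catalysed methanolysis (transesterification) of two aryl acetates, which are activated esters of acidic phenols; the aldehyde and the prenyl groups are inert to carbonate in methanol.

Step 5
Reactants: 6 2,4-dihydroxy-3,5-bis(3-methylbut-2-enyl)benzaldehyde
Product: 7 4-(tert-butyldimethylsilyloxy)-2-hydroxy-3,5-bis(3-methylbut-2-enyl)benzaldehyde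
Conditions: TBSCl (1.05 equiv), imidazole (2.2 equiv), DMF, 0 °C to rt
Reagents that add atoms: tert-butyldimethylsilyl chloride, CC(C)(C)[Si](C)(C)Cl
Why: Site-selective silylation; the C2 hydroxyl is held in a six-membered hydrogen bond to the formyl oxygen and is much less nucleophilic than the more acidic C4 hydroxyl, so one equivalent of silyl chloride should go to O4 despite the two flanking prenyl groups.

Step 6
Reactants: 8 3-bromo-4-hydroxybenzaldehyde
Product: 9 3-bromo-4-(tert-butyldimethylsilyloxy)benzaldehyde
Conditions: TBSCl (1.2 equiv), imidazole (2.5 equiv), CH2Cl2, rt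
Reagents that add atoms: tert-butyldimethylsilyl chloride, CC(C)(C)[Si](C)(C)Cl
Why: Standard silylation of the only hydroxyl group; it removes the acidic proton before the Stille coupling and installs the ether that keeps the later styrene electron-rich.

Step 7
Reactants: 9 3-bromo-4-(tert-butyldimethylsilyloxy)benzaldehyde; 4 tributyl(3-methylbut-2-enyl)stannane
Product: 10 4-(tert-butyldimethylsilyloxy)-3-(3-methylbut-2-enyl)benzaldehyde
Conditions: 4 (1.3 equiv), Pd(PPh3)4 (5 mol%), toluene, 105 °C
Reagents that add atoms: tributyl(3-methylbut-2-enyl)stannane (compound 4), CC(C)=CC[Sn](CCCC)(CCCC)CCCC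
Why: Stille coupling of an aryl bromide with the allylic stannane under neutral, fluoride-free conditions, so that the aldehyde and the aryl silyl ether are retained and the prenyl group is transferred in its linear form.

Step 8
Reactants: 10 4-(tert-butyldimethylsilyloxy)-3-(3-methylbut-2-enyl)benzaldehyde
Product: 11 tert-butyldimethyl[2-(3-methylbut-2-enyl)-4-vinylphenoxy]silane
Conditions: Ph3PCH3Br (1.5 equiv), KOtBu (1.4 equiv), THF, 0 °C; then 10, 0 °C to rt
Reagents that add atoms: methyltriphenylphosphonium bromide, C[P+](c1ccccc1)(c1ccccc1)c1ccccc1.[Br-]
Why: Wittig methylenation of an aromatic aldehyde with the non-stabilised ylide, fast at 0 °C and compatible with the aryl silyl ether and the trisubstituted alkene; the styrene should be stored cold and used promptly.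

Step 9
Reactants: 7 4-(tert-butyldimethylsilyloxy)-2-hydroxy-3,5-bis(3-methylbut-2-enyl)benzaldehyde; 11 tert-butyldimethyl[2-(3-methylbut-2-enyl)-4-vinylphenoxy]silane
Product: 14 (2S)-7-(tert-butyldimethylsilyloxy)-2-[4-(tert-butyldimethylsilyloxy)-3-(3-methylbut-2-enyl)phenyl]-4-methoxy-6,8-bis(3-methylbut-2-enyl)chromane (C4 epimers), via dimethyl acetal 12 (not isolated), via 4-methoxy ortho-quinone methide 13 (not isolated)
Conditions: 7 (1.0 equiv), 11 (1.5 equiv, slow addition), HC(OMe)3 (1.5 equiv), confined BINOL-derived imidodiphosphorimidate Brønsted acid (N-triflyl, 3,3'-diaryl; 5 mol%), 5 Å MS, toluene, −40 °C; Et3N quench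
Reagents that add atoms: trimethyl orthoformate, COC(OC)OC
Why: Proposed new method: the acid and the orthoformate convert 7 into acetal 12, which ionises with loss of methanol to the O-protonated 4-methoxy ortho-quinone methide 13, held as a contact ion pair with the confined chiral anion through a hydrogen bond to the phenolic OH. The closest known reaction types are the achiral acid-promoted three-component coupling of salicylaldehydes, orthoformates and styrenes to 4-alkoxyflavans and chiral Brønsted acid catalysed cycloadditions of ortho-quinone methides; their enantioselective intermolecular combination with a styrene has not been shown. Styrene 11 adds in an inverse-electron-demand oxa-[4+2] cycloaddition that is concerted but asynchronous: its terminal carbon bonds to the methide carbon (C3–C4) ahead of capture of the developing benzylic cation by the phenolic oxygen (O1–C2), which closes ring C as a six-membered ring and restores the aromaticity of ring A. Regiochemistry follows from polarity, since the para silyloxy group of 11 makes the CH2 terminus the nucleophile and stabilises positive charge at the carbon that becomes C2, so the aryl group ends at C2. C2 is set by the chiral anion, whose confined pocket shields one face of the heterodiene and fixes the orientation of the incoming styrene; C4 is left uncontrolled apart from an expected cis preference and is erased in steps 10 and 11. Chemoselectivity for the styrene over the three prenyl alkenes should follow from the much higher nucleophilicity of a para-oxygenated styrene compared with a trialkyl-substituted alkene, and low temperature with a low loading of a confined acid should keep the ortho prenyl group of 7 from cyclising onto the free phenol and 11 from oligomerising. A non-polar solvent is chosen to keep the ion pair tight, because in a stepwise, solvent-separated pathway the configuration at C2 would depend on both the face of 13 that is attacked and the cis/trans ratio of the ring closure.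

Step 10
Reactants: 14 (2S)-7-(tert-butyldimethylsilyloxy)-2-[4-(tert-butyldimethylsilyloxy)-3-(3-methylbut-2-enyl)phenyl]-4-methoxy-6,8-bis(3-methylbut-2-enyl)chromane (C4 epimers)
Product: 15 (2S)-7-(tert-butyldimethylsilyloxy)-2-[4-(tert-butyldimethylsilyloxy)-3-(3-methylbut-2-enyl)phenyl]-6,8-bis(3-methylbut-2-enyl)chroman-4-ol (C4 epimers)
Conditions: CSA (10 mol%), THF/H2O (4:1), 0 °C to rt
Reagents that add atoms: water, O
Why: Acid-catalysed solvolysis of a benzylic methyl ether through the C4 cation, which is stabilised by O1 and by the para silyloxy group of ring A and therefore forms far more easily than a cation at C2; the large excess of water drives the exchange, and no free phenol is present to attack a prenyl group.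

Step 11
Reactants: 15 (2S)-7-(tert-butyldimethylsilyloxy)-2-[4-(tert-butyldimethylsilyloxy)-3-(3-methylbut-2-enyl)phenyl]-6,8-bis(3-methylbut-2-enyl)chroman-4-ol (C4 epimers)
Product: 16 (2S)-7-(tert-butyldimethylsilyloxy)-2-[4-(tert-butyldimethylsilyloxy)-3-(3-methylbut-2-enyl)phenyl]-6,8-bis(3-methylbut-2-enyl)chroman-4-one
Conditions: Dess–Martin periodinane (1.3 equiv), pyridine (3 equiv), CH2Cl2, 0 °C to rt
Reagents that add atoms: none
Why: Dess–Martin oxidation of a secondary benzylic alcohol under buffered, non-basic conditions; both C4 epimers converge on one ketone, the alkenes and silyl ethers are inert, and C2 is not exposed to base once it has become β to a carbonyl.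

Step 12
Reactants: 16 (2S)-7-(tert-butyldimethylsilyloxy)-2-[4-(tert-butyldimethylsilyloxy)-3-(3-methylbut-2-enyl)phenyl]-6,8-bis(3-methylbut-2-enyl)chroman-4-one
Product: 17 (2S)-7-hydroxy-2-[4-hydroxy-3-(3-methylbut-2-enyl)phenyl]-6,8-bis(3-methylbut-2-enyl)chroman-4-one
Conditions: TBAF (2.5 equiv), AcOH (2.5 equiv), THF, 0 °C
Reagents that add atoms: none
Why: Fluoride-induced cleavage of both aryl silyl ethers; acetic acid protonates the phenoxides as they form, so that neither retro-oxa-Michael opening of ring C nor opening through the 4'-phenoxide should erode C2, and the medium is not acidic enough to cyclise a prenyl group.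

**Compound list**

1 | 2,4-dihydroxybenzaldehyde | O=Cc1ccc(O)cc1O | starting material
2 | 3,5-dibromo-2,4-dihydroxybenzaldehyde | O=Cc1cc(Br)c(O)c(Br)c1O | intermediate
3 | 2,4-diacetoxy-3,5-dibromobenzaldehyde | CC(=O)Oc1c(Br)cc(C=O)c(OC(C)=O)c1Br | intermediate
4 | tributyl(3-methylbut-2-enyl)stannane | CC(C)=CC[Sn](CCCC)(CCCC)CCCC | starting material
5 | 2,4-diacetoxy-3,5-bis(3-methylbut-2-enyl)benzaldehyde | CC(=O)Oc1c(CC=C(C)C)cc(C=O)c(OC(C)=O)c1CC=C(C)C | intermediate
6 | 2,4-dihydroxy-3,5-bis(3-methylbut-2-enyl)benzaldehyde | O=Cc1cc(CC=C(C)C)c(O)c(CC=C(C)C)c1O | intermediate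
7 | 4-(tert-butyldimethylsilyloxy)-2-hydroxy-3,5-bis(3-methylbut-2-enyl)benzaldehyde | O=Cc1cc(CC=C(C)C)c(O[Si](C)(C)C(C)(C)C)c(CC=C(C)C)c1O | intermediate
8 | 3-bromo-4-hydroxybenzaldehyde | O=Cc1ccc(O)c(Br)c1 | starting material
9 | 3-bromo-4-(tert-butyldimethylsilyloxy)benzaldehyde | O=Cc1ccc(O[Si](C)(C)C(C)(C)C)c(Br)c1 | intermediate
10 | 4-(tert-butyldimethylsilyloxy)-3-(3-methylbut-2-enyl)benzaldehyde | O=Cc1ccc(O[Si](C)(C)C(C)(C)C)c(CC=C(C)C)c1 | intermediate
11 | tert-butyldimethyl[2-(3-methylbut-2-enyl)-4-vinylphenoxy]silane | C=Cc1ccc(O[Si](C)(C)C(C)(C)C)c(CC=C(C)C)c1 | intermediate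
12 | 3-(tert-butyldimethylsilyloxy)-6-(dimethoxymethyl)-2,4-bis(3-methylbut-2-enyl)phenol (dimethyl acetal of 7) | COC(OC)c1cc(CC=C(C)C)c(O[Si](C)(C)C(C)(C)C)c(CC=C(C)C)c1O | intermediate
13 | (E)-3-(tert-butyldimethylsilyloxy)-6-(methoxymethylidene)-2,4-bis(3-methylbut-2-enyl)cyclohexa-2,4-dien-1-one (4-methoxy ortho-quinone methide, reacting as its O-protonated ion pair) | CO/C=C1\C=C(CC=C(C)C)C(O[Si](C)(C)C(C)(C)C)=C(CC=C(C)C)C1=O | intermediate
14 | (2S)-7-(tert-butyldimethylsilyloxy)-2-[4-(tert-butyldimethylsilyloxy)-3-(3-methylbut-2-enyl)phenyl]-4-methoxy-6,8-bis(3-methylbut-2-enyl)chromane, C4 epimers | CC(C)=CCc1cc([C@@H]2CC(OC)c3cc(CC=C(C)C)c(O[Si](C)(C)C(C)(C)C)c(CC=C(C)C)c3O2)ccc1O[Si](C)(C)C(C)(C)C | intermediate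
15 | (2S)-7-(tert-butyldimethylsilyloxy)-2-[4-(tert-butyldimethylsilyloxy)-3-(3-methylbut-2-enyl)phenyl]-6,8-bis(3-methylbut-2-enyl)chroman-4-ol, C4 epimers | CC(C)=CCc1cc([C@@H]2CC(O)c3cc(CC=C(C)C)c(O[Si](C)(C)C(C)(C)C)c(CC=C(C)C)c3O2)ccc1O[Si](C)(C)C(C)(C)C | intermediate
16 | (2S)-7-(tert-butyldimethylsilyloxy)-2-[4-(tert-butyldimethylsilyloxy)-3-(3-methylbut-2-enyl)phenyl]-6,8-bis(3-methylbut-2-enyl)chroman-4-one | CC(C)=CCc1cc([C@@H]2CC(=O)c3cc(CC=C(C)C)c(O[Si](C)(C)C(C)(C)C)c(CC=C(C)C)c3O2)ccc1O[Si](C)(C)C(C)(C)C | intermediate
17 | (2S)-7-hydroxy-2-[4-hydroxy-3-(3-methylbut-2-enyl)phenyl]-6,8-bis(3-methylbut-2-enyl)chroman-4-one | CC(C)=CCc1cc([C@@H]2CC(=O)c3cc(CC=C(C)C)c(O)c(CC=C(C)C)c3O2)ccc1O | target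

**Step count and risks**

Total: 12 steps. Longest linear sequence: 9 steps (steps 1–5, then 9–12). The ring B branch (steps 6–8) joins at step 9.

Least certain steps:

- **Step 9 (key step).**
  - Most likely failure: poor facial selectivity, because no intermolecular enantioselective version of this cycloaddition is established and a loosely bound ion pair would let the styrene approach either face.
  - Further hazards: a stepwise pathway that couples C2 to the uncontrolled cis/trans closure; acid-induced oligomerisation of the electron-rich styrene; cyclisation of the ortho prenyl group of 7 onto its free phenol; loss of the ring A silyl group by methanolysis of the cationic intermediate; and erosion of ee by re-ionisation of O1–C2 in the product.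
  - Fallback (known chemistry), from 7 and 11, returning at 16: the coupling is run in its established achiral form (Sc(OTf)3, 10 mol%, HC(OMe)3, CH2Cl2, 0 °C) to give the racemic 4-methoxyflavan F1. Steps 10 and 11 applied unchanged give the racemic flavan-4-ol F2 and the racemic bis-silyl flavanone F3. Kinetic resolution of F3 by asymmetric transfer hydrogenation (RuCl[(R,R)-TsDPEN](p-cymene) or its enantiomer, whichever reduces the (2R) ketone faster; HCO2H/Et3N, rt, run slightly past half conversion) turns the (2R) enantiomer into the cis-(2R,4R)-flavan-4-ol F4, which is separated, and leaves (2S)-16. At most half of the material is carried on.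

- **Step 3.**
  - Most likely failure: allylic transposition during transfer of the prenyl group (1,1-dimethylallyl isomers), and slow coupling with hydrodebromination at the C3 bromide, which is flanked by two acetoxy groups.
  - Fallback, from 3, returning at 5: twofold Stille coupling with allyltributylstannane (Pd(PPh3)4, toluene, 105 °C), where transposition is irrelevant, gives 2,4-diacetoxy-3,5-diallylbenzaldehyde F5. Cross-metathesis of both allyl groups with 2-methylbut-2-ene (second-generation Grubbs catalyst RuCl2(=CHPh)(H2IMes)(PCy3), CH2Cl2, 40 °C) then gives 5.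

- **Step 10.**
  - Most likely failure: elimination from the C4 cation to the 2H-chromene instead of capture by water; on prolonged exposure, acid-induced ionisation of O1–C2 with loss of configuration.
  - Fallback, from 14, returning at 16 without passing through 15: oxidative cleavage of the benzylic methyl ether with DDQ (1.2 equiv, CH2Cl2/pH 7 buffer, 0 °C). DDQ should remove hydride from C4, the most hydridic C–H (α to the methoxy oxygen and ortho/para to two ring A oxygens), and water converts the resulting oxocarbenium ion into the ketone. This fallback makes no new compound (F0).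

- **Step 12.**
  - Most likely failure: opening of ring C under the basicity of fluoride or phenoxide (retro-oxa-Michael to the chalcone, or opening through the 4'-phenoxide) with racemisation at C2; slow cleavage at the hindered C7 silyl ether would lengthen the exposure.
  - Fallback, from 15, returning at 17: the silyl groups are removed before the carbonyl exists (TBAF/AcOH, THF, 0 °C), giving (2S)-2-[4-hydroxy-3-(3-methylbut-2-enyl)phenyl]-6,8-bis(3-methylbut-2-enyl)chromane-4,7-diol F6. Without the ketone, no β-elimination pathway is available. The benzylic C4 alcohol, para to the free C7 hydroxyl, is then oxidised selectively with MnO2 (CH2Cl2, rt) to give 17.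

**Further compounds**

F1 | step 9 | (2RS,4RS)-7-(tert-butyldimethylsilyloxy)-2-[4-(tert-butyldimethylsilyloxy)-3-(3-methylbut-2-enyl)phenyl]-4-methoxy-6,8-bis(3-methylbut-2-enyl)chromane (racemate, C4 epimers) | CC(C)=CCc1cc(C2CC(OC)c3cc(CC=C(C)C)c(O[Si](C)(C)C(C)(C)C)c(CC=C(C)C)c3O2)ccc1O[Si](C)(C)C(C)(C)C
F2 | step 9 | racemic 7-(tert-butyldimethylsilyloxy)-2-[4-(tert-butyldimethylsilyloxy)-3-(3-methylbut-2-enyl)phenyl]-6,8-bis(3-methylbut-2-enyl)chroman-4-ol (C4 epimers) | CC(C)=CCc1cc(C2CC(O)c3cc(CC=C(C)C)c(O[Si](C)(C)C(C)(C)C)c(CC=C(C)C)c3O2)ccc1O[Si](C)(C)C(C)(C)C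
F3 | step 9 | racemic 7-(tert-butyldimethylsilyloxy)-2-[4-(tert-butyldimethylsilyloxy)-3-(3-methylbut-2-enyl)phenyl]-6,8-bis(3-methylbut-2-enyl)chroman-4-one | CC(C)=CCc1cc(C2CC(=O)c3cc(CC=C(C)C)c(O[Si](C)(C)C(C)(C)C)c(CC=C(C)C)c3O2)ccc1O[Si](C)(C)C(C)(C)C
F4 | step 9 | (2R,4R)-7-(tert-butyldimethylsilyloxy)-2-[4-(tert-butyldimethylsilyloxy)-3-(3-methylbut-2-enyl)phenyl]-6,8-bis(3-methylbut-2-enyl)chroman-4-ol (cis) | CC(C)=CCc1cc([C@H]2C[C@@H](O)c3cc(CC=C(C)C)c(O[Si](C)(C)C(C)(C)C)c(CC=C(C)C)c3O2)ccc1O[Si](C)(C)C(C)(C)C
F5 | step 3 | 2,4-diacetoxy-3,5-diallylbenzaldehyde | CC(=O)Oc1c(CC=C)cc(C=O)c(OC(C)=O)c1CC=C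
F0 | step 10 | none | none
F6 | step 12 | (2S)-2-[4-hydroxy-3-(3-methylbut-2-enyl)phenyl]-6,8-bis(3-methylbut-2-enyl)chromane-4,7-diol (C4 epimers) | CC(C)=CCc1cc([C@@H]2CC(O)c3cc(CC=C(C)C)c(O)c(CC=C(C)C)c3O2)ccc1O
A1 | alternative 1 | 2,6-bis(3-methylbut-2-enyl)-3-(triisopropylsilyloxy)phenol | Oc1c(CC=C(C)C)ccc(O[Si](C(C)C)(C(C)C)C(C)C)c1CC=C(C)C
A2 | alternative 1 | (E)-1-diazo-7-methylocta-3,6-dien-2-one | [N-]=[N+]=CC(=O)/C=C/CC=C(C)C
A3 | alternative 1 | triisopropyl[(5-methylhex-4-en-1-ynyl)oxy]silane | CC(C)=CCC#CO[Si](C(C)C)(C(C)C)C(C)C
A4 | alternative 2 | (2S)-2-[4-(tert-butyldimethylsilyloxy)-3-(3-methylbut-2-enyl)phenyl]-7-hydroxy-6,8-bis(3-methylbut-2-enyl)chroman-4-one | CC(C)=CCc1cc([C@@H]2CC(=O)c3cc(CC=C(C)C)c(O)c(CC=C(C)C)c3O2)ccc1O[Si](C)(C)C(C)(C)C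
A5 | alternative 2 | (2S)-2-[4-(tert-butyldimethylsilyloxy)-3-(3-methylbut-2-enyl)phenyl]-5-iodo-2,3-dihydro-4H-pyran-4-one | CC(C)=CCc1cc([C@@H]2CC(=O)C(I)=CO2)ccc1O[Si](C)(C)C(C)(C)C
A6 | alternative 2 | trimethyl{[1-methoxy-7-methyl-2-(3-methylbut-2-enyl)octa-1,3,6-trien-3-yl]oxy}silane (alkene geometry not defined) | COC=C(CC=C(C)C)C(O[Si](C)(C)C)=CCC=C(C)C
A7 | alternative 3 | (2S)-4-(tert-butyldimethylsilyloxy)-7-(methoxymethoxy)-2-[4-(methoxymethoxy)-3-(3-methylbut-2-enyl)phenyl]-6,8-bis(3-methylbut-2-enyl)chromane (C4 epimers) | CC(C)=CCc1cc([C@@H]2CC(O[Si](C)(C)C(C)(C)C)c3cc(CC=C(C)C)c(OCOC)c(CC=C(C)C)c3O2)ccc1OCOC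
A8 | alternative 3 | (1S)-3-[2-bromo-4-(methoxymethoxy)-3,5-bis(3-methylbut-2-enyl)phenyl]-3-(tert-butyldimethylsilyloxy)-1-[4-(methoxymethoxy)-3-(3-methylbut-2-enyl)phenyl]propan-1-ol (C3 epimers) | CC(C)=CCc1cc([C@@H](O)CC(O[Si](C)(C)C(C)(C)C)c2cc(CC=C(C)C)c(OCOC)c(CC=C(C)C)c2Br)ccc1OCOC
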